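**Assumptions (one line each):**
- (R)-Mevalonolactone is available from a catalogue supplier (or by resolving the racemate).
- 3-(Silyloxymethyl)furans lithiate at C2.
- The Mg-mediated iodo-Morita–Baylis–Hillman reaction works with formaldehyde.
- Sesquiterpene numbering is used throughout: C1–C10 ring, C11 lactone α-carbon, C12 lactone C=O, C13 =CH2, C14 the C10 methyl, C15 the CH2OH on C4.

## Retrosynthetic overview
1. Niveusin B comes from global desilylation of the 10-membered keto-lactone 19. The bridging C3–O–C10 hemiketal closes spontaneously at this last step, so the THF ring is the last ring formed.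
2. The carbocycle, the α-methylene-γ-lactone and the C6/C7 stereocentres form together in one intramolecular Nozaki–Hiyama–Kishi (NHK) allylation/lactonization. The allyl bromide is a 2-(bromomethyl)alk-2-enoate and the electrophile is a Z-4-oxoenal (18).
3. The Z-4-oxoenal (18) is unmasked by oxidising a 2-alkyl-3-(silyloxymethyl)furan. The furan fixes the cis relationship of C3 and C6 across C4=C5.
4. The furan-bearing aldehyde 7 comes from (R)-mevalonolactone (sets C10) and 3-furanmethanol. It is joined to an iodoacrylate by NHK vinylation, and C8 is set by CBS reduction of the enone, followed by angelate formation.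

## Route

**Step 1**
Reactants: 1 (3-furanmethanol)
Product: 2 (tert-butyldimethyl(furan-3-ylmethoxy)silane)
Conditions: TBSCl, imidazole, CH2Cl2, 0 °C → rt
Reagents that add atoms: TBSCl, CC(C)(C)[Si](C)(C)Cl
Why: Silylation protects the alcohol so that C2 of the furan can be lithiated later. No stereocentre is involved.

**Step 2**
Reactants: 3 ((R)-mevalonolactone)
Product: 4 ((R)-4-methyl-4-(triethylsilyloxy)tetrahydropyran-2-one)
Conditions: TESOTf, 2,6-lutidine, CH2Cl2, −78 → 0 °C
Reagents that add atoms: TESOTf, CC[Si](CC)(CC)OS(=O)(=O)C(F)(F)F
Why: The tertiary alcohol is capped so that it cannot undergo β-elimination or retro-aldol later as a β-oxy carbonyl. The C10 stereocentre comes from the chiral pool and is never touched.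

**Step 3**
Reactants: 2; 4
Product: 5 (furyl ketone with a free primary alcohol; ring-chain tautomer of a lactol)
Conditions: n-BuLi, THF, −78 → 0 °C to lithiate 2 at C2; then add 4 at −78 °C and quench with NH4Cl
Reagents that add atoms: none
Why: Directed C2-lithiation followed by nucleophilic acyl addition to the lactone (ring-opening to the hydroxy-ketone) attaches furan C3 to the C2 carbonyl and differentiates the two arms of the mevalonate. No stereocentre is formed.

**Step 4**
Reactants: 5
Product: 6 (primary alcohol with the furan–CH2CH2 chain)
Conditions: (a) TsNHNH2, MeOH, rt; (b) catecholborane, CHCl3, 0 °C, then NaOAc·3H2O, reflux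
Reagents that add atoms: none (the Ts and catechol groups are not retained)
Why: Reduction of the furyl-ketone tosylhydrazone (Kabalka variant of the Caglioti reaction) converts C=O to CH2 under non-acidic conditions that tolerate the silyl ethers and the furan. No stereocentre is formed.

**Step 5**
Reactants: 6
Product: 7 (β-silyloxy aldehyde, C8 aldehyde)
Conditions: Dess–Martin periodinane, NaHCO3, CH2Cl2, 0 °C
Reagents that add atoms: none
Why: Dess–Martin oxidation of a primary alcohol is mild and leaves the furan and the silyl ethers intact. The aldehyde is used immediately.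

**Step 6**
Reactants: 8 (methyl propiolate)
Product: 9 (methyl (Z)-2-(hydroxymethyl)-3-iodoacrylate)
Conditions: MgI2, (CH2O)n, Et2O/CH2Cl2, 0 °C → rt
Reagents that add atoms: MgI2, I[Mg]I; paraformaldehyde, C=O
Why: Anti conjugate addition of iodide to the propiolate gives a magnesium allenolate, and aldol with formaldehyde follows (iodo-Morita–Baylis–Hillman reaction). This sets the alkene with I cis to CO2Me.

**Step 7**
Reactants: 9
Product: 10 (the TES ether of 9)
Conditions: TESCl, imidazole, DMF, 0 °C
Reagents that add atoms: TESCl, CC[Si](CC)(CC)Cl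
Why: Silylation protects the primary allylic alcohol for the NHK coupling. The TES group can later be removed selectively from this primary position.

**Step 8**
Reactants: 7; 10
Product: 11 (allylic alcohol, C8 epimer mixture)
Conditions: CrCl2 (excess), NiCl2 (cat.), DMF, rt
Reagents that add atoms: none
Why: Ni/Cr-mediated vinylation of the aldehyde (NHK) retains the alkene geometry. The new C8 centre is formed unselectively and is reset in steps 9–10.

**Step 9**
Reactants: 11
Product: 12 (enone)
Conditions: Dess–Martin periodinane, NaHCO3, CH2Cl2, rt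
Reagents that add atoms: none
Why: Oxidation of the secondary allylic alcohol to the ketone converges both C8 epimers into a single prochiral enone.

**Step 10**
Reactants: 12
Product: 13 ((8R)-allylic alcohol)
Conditions: (S)-Me-CBS (0.2 equiv), BH3·SMe2, THF, −20 °C
Reagents that add atoms: none
Why: CBS reduction is reagent-controlled and sets C8 as R. By the acetophenone analogy the (S)-catalyst should give R; confirm by Mosher analysis and switch catalyst enantiomer if needed. The remote C10 centre has little influence.

**Step 11**
Reactants: 13; 14 (angelic acid)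
Product: 15 (C8 angelate)
Conditions: 14, 2,4,6-Cl3C6H2COCl, Et3N, THF; then add 13, DMAP, toluene, rt
Reagents that add atoms: none (the angeloyl group comes from 14)
Why: Yamaguchi esterification through the mixed anhydride acylates the hindered secondary alcohol with minimal Z→E (angelate→tigloate) isomerisation. C8 is unchanged.

**Step 12**
Reactants: 15
Product: 16 (free primary allylic alcohol)
Conditions: PPTS (0.1 equiv), MeOH, 0 °C → rt
Reagents that add atoms: none
Why: A primary TES ether is cleaved selectively over the tertiary TES ether, the primary TBS ether, the angelate and the furan.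

**Step 13**
Reactants: 16
Product: 17 (E-allylic bromide, 2-(bromomethyl)alk-2-enoate)
Conditions: PPh3, CBr4, CH2Cl2, 0 °C
Reagents that add atoms: CBr4, BrC(Br)(Br)Br
Why: Appel bromination (SN2) converts the primary allylic alcohol to the bromide, which is the allylchromium precursor for the macrocyclisation. No stereocentre is formed.

**Step 14**
Reactants: 17
Product: 18 (Z-4-oxo-2-enal, ketoaldehyde)
Conditions: DMDO in acetone, −20 → 0 °C; crude product used at once
Reagents that add atoms: DMDO, CC1(C)OO1
Why: Oxidative opening of the 2-alkylfuran gives a cis-ene-1,4-dicarbonyl. The cis relationship of C3 and C6 across C4=C5 is inherited from the ring, which sets the Z alkene of the target.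

**Step 15**
Reactants: 18
Product: 19 (10-membered keto-lactone, α-methylene-γ-lactone)
Conditions: CrCl2 (≈8 equiv), NiCl2 (cat.), DMF, ≈3 mM (syringe-pump addition), rt; lactonisation in situ or on work-up
Reagents that add atoms: none
Why: An intramolecular NHK allylation (Hoffmann-type allylation/lactonisation) forms C6–C7 by γ-attack of the allylchromium on the aldehyde. The anti-selective chair-like transition state should give the 6,7-trans relationship. The new alkoxide closes onto the methyl ester to give the lactone and restore the exocyclic methylene. The aldehyde is much more reactive than the C3 ketone, so the ketone survives.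

**Step 16**
Reactants: 19
Product: 20 (niveusin B)
Conditions: HF·pyridine, pyridine, THF, 0 °C → rt
Reagents that add atoms: none
Why: Fluoride removes the C15 TBS and the C10 tertiary TES groups. The freed tertiary OH adds transannularly to the C3 ketone to form the bridged hemiketal. The 2,5-cis geometry of the bridging THF allows only one C3 epimer, and that is the (3R) configuration of the target.

## Compound list
| # | Name | SMILES | Role |
|---|---|---|---|
| 1 | 3-Furanmethanol | OCc1ccoc1 | starting material |
| 2 | 3-(TBS-oxymethyl)furan | CC(C)(C)[Si](C)(C)OCc1ccoc1 | intermediate |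
| 3 | (R)-Mevalonolactone | O=C1C[C@](C)(O)CCO1 | starting material |
| 4 | (R)-TES-mevalonolactone | CC[Si](CC)(CC)O[C@]1(C)CCOC(=O)C1 | intermediate |
| 5 | Furyl hydroxy-ketone | O=C(C[C@](C)(O[Si](CC)(CC)CC)CCO)c1occc1CO[Si](C)(C)C(C)(C)C | intermediate |
| 6 | Furyl alcohol (ketone reduced to CH2) | OCC[C@@](C)(O[Si](CC)(CC)CC)CCc1occc1CO[Si](C)(C)C(C)(C)C | intermediate |
| 7 | C8 aldehyde | O=CC[C@@](C)(O[Si](CC)(CC)CC)CCc1occc1CO[Si](C)(C)C(C)(C)C | intermediate |
| 8 | Methyl propiolate | C#CC(=O)OC | starting material |
| 9 | Methyl (Z)-2-(hydroxymethyl)-3-iodoacrylate | I/C=C(/CO)C(=O)OC | intermediate |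
| 10 | TES ether of 9 | I/C=C(/CO[Si](CC)(CC)CC)C(=O)OC | intermediate |
| 11 | Allylic alcohol (C8 epimers) | COC(=O)/C(CO[Si](CC)(CC)CC)=C\C(O)C[C@@](C)(O[Si](CC)(CC)CC)CCc1occc1CO[Si](C)(C)C(C)(C)C | intermediate |
| 12 | Enone | COC(=O)/C(CO[Si](CC)(CC)CC)=C\C(=O)C[C@@](C)(O[Si](CC)(CC)CC)CCc1occc1CO[Si](C)(C)C(C)(C)C | intermediate |
| 13 | (8R)-Allylic alcohol | COC(=O)/C(CO[Si](CC)(CC)CC)=C\[C@H](O)C[C@@](C)(O[Si](CC)(CC)CC)CCc1occc1CO[Si](C)(C)C(C)(C)C | intermediate |
| 14 | Angelic acid | O=C(O)/C(C)=C\C | starting material |
| 15 | C8 angelate | COC(=O)/C(CO[Si](CC)(CC)CC)=C\[C@H](OC(=O)/C(C)=C\C)C[C@@](C)(O[Si](CC)(CC)CC)CCc1occc1CO[Si](C)(C)C(C)(C)C | intermediate |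
| 16 | Primary allylic alcohol | COC(=O)/C(CO)=C\[C@H](OC(=O)/C(C)=C\C)C[C@@](C)(O[Si](CC)(CC)CC)CCc1occc1CO[Si](C)(C)C(C)(C)C | intermediate |
| 17 | Allylic bromide | COC(=O)/C(CBr)=C\[C@H](OC(=O)/C(C)=C\C)C[C@@](C)(O[Si](CC)(CC)CC)CCc1occc1CO[Si](C)(C)C(C)(C)C | intermediate |
| 18 | Z-4-Oxoenal | COC(=O)/C(CBr)=C\[C@H](OC(=O)/C(C)=C\C)C[C@@](C)(O[Si](CC)(CC)CC)CCC(=O)/C(CO[Si](C)(C)C(C)(C)C)=C\C=O | intermediate |
| 19 | 10-Membered keto-lactone | C=C1C(=O)O[C@@H]2/C=C(/CO[Si](C)(C)C(C)(C)C)C(=O)CC[C@](C)(O[Si](CC)(CC)CC)C[C@@H](OC(=O)/C(C)=C\C)[C@@H]12 | intermediate |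
| 20 | Niveusin B | C=C1C(=O)O[C@@H]2/C=C(/CO)[C@@]3(O)CC[C@@](C)(C[C@@H](OC(=O)/C(C)=C\C)[C@@H]12)O3 | target |

## Step count
- Total steps: 16.
- Longest linear sequence: 13 (3 → 4 → 5 → 6 → 7 → 11 → 12 → 13 → 15 → 16 → 17 → 18 → 19 → 20). The furan arm (step 1) and the iodoacrylate arm (steps 6–7) are convergent.

## Three steps most likely to fail
1. **Step 15 (macro-NHK/lactonisation).** A strained 10-membered ring must close with the correct C6/C7 trans stereochemistry.
   - Fallback: close the same C6–C7 bond by a Lewis-acid-promoted intramolecular allylstannane–aldehyde cyclisation (Marshall/Keck-type, open transition state). For this, convert 17 into the allylstannane before the furan oxidation.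
2. **Step 14 (furan → Z-ketoenal).** The product is labile and can isomerise to the E-enone or over-oxidise.
   - Fallback: oxidise with NBS in MeOH to the stable 2,5-dimethoxy-2,5-dihydrofuran and use an allylsilane in place of the allyl bromide. Close the ring by TiCl4-promoted intramolecular Sakurai allylation of the oxocarbenium, then open the dihydrofuran with aqueous acid.
3. **Step 4 (furyl ketone → CH2).** The β-silyloxy ketone can eliminate, and hydrazone formation on the conjugated furyl ketone may be sluggish.
   - Fallback: change the sequence. Reduce lactone 4 with DIBAL to the lactol, add the furyllithium to give the secondary furfuryl alcohol, then deoxygenate by Barton–McCombie (xanthate, Bu3SnH).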